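## Plan

1. Retrosynthesis: remove the two silyl ethers, then cut the C15′–C14′ single bond. It joins two (E)-alkenyl CH carbons (C15=C15′ unsubstituted; the methyl sits on C13′, not C14′), held away from the acid-labile 2,5-dihydrofuran (ring C: O, C5′, C6′, C7′, C8′) by the C9′–C13′ diene and from the tertiary allylic C6–OH of ring A by the C7–C14 tetraene. A neutral, stereoretentive alkenyl–alkenyl Stille coupling of a C21 pentaenylstannane with a C19 trienyl iodide can therefore close the chromophore last.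
2. Both halves are cut back to one epoxy aldehyde (ring plus C7) from (−)-actinol: half A at C11=C12 and C7=C8 (Horner–Wadsworth–Emmons), half B at C11′=C12′ (Horner–Wadsworth–Emmons), O–C8′ (allene cyclisation) and C8′–C9′ (Sonogashira).
3. Forward: actinol → enol triflate → ester → allylic alcohol → anti epoxide → aldehyde (steps 1–6); half B: alkyne → enyne ester → allene → ring C → iodotriene (steps 7–16); half A: dienoate → 5,6-diol → C20 aldehyde → stannane (steps 17–25); coupling (step 26); desilylation (step 27).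
4. Stereochemistry: C3/C3′ from actinol; C5, C5′ (and C6 provisionally) from a reagent-controlled Sharpless epoxidation; C6 by inversion when water opens the epoxide; C8′ from the allene axis (SN2′ hydride delivery), transferred to carbon in the gold-catalysed ring closure.
5. All chain alkenes are (E): from Horner–Wadsworth–Emmons steps, syn-carboalumination, (E)-enol triflate formation, Takai-type olefination and stereoretentive couplings.

Key step: step 26

Remark: carotenoid numbering is used (ring A C1–C6, chain C7–C15, then C15′–C8′, rings B and C primed); TBS = tert-butyldimethylsilyl. (4R,6R)-Actinol, methyl acetoacetate, propargyl alcohol, the (E)-C5 phosphonate 23 and dibromomethane are taken as purchasable.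

## Route

Step 1
Reactants: 1 (4R,6R)-4-hydroxy-2,2,6-trimethylcyclohexanone [(−)-actinol]
Product: 2 (4R,6R)-4-(TBSO)-2,2,6-trimethylcyclohexanone
Conditions: TBSCl, imidazole, DMF, rt
Reagents that add atoms: tert-butyldimethylsilyl chloride, CC(C)(C)[Si](C)(C)Cl
Why: Imidazole-promoted silyl ether formation masks the secondary C3 hydroxyl for the enolate, hydride and acid steps that follow; no stereocentre is touched.

Step 2
Reactants: 2 (4R,6R)-4-(TBSO)-2,2,6-trimethylcyclohexanone
Product: 4 (R)-4-(TBSO)-2,6,6-trimethylcyclohex-1-en-1-yl trifluoromethanesulfonate, via lithium enolate 3 (not isolated)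
Conditions: LiN(iPr)2, THF, −78 °C; then PhNTf2, −78 °C → rt
Reagents that add atoms: N-phenylbis(trifluoromethanesulfonimide), FC(F)(F)S(=O)(=O)N(c1ccccc1)S(=O)(=O)C(F)(F)F
Why: The ketone can enolise only toward C5 (C1 is quaternary), so deprotonation and O-triflation of the enolate should give the tetrasubstituted enol triflate regiospecifically (enol triflate formation); the C5 stereocentre of actinol is erased on purpose.

Step 3
Reactants: 4 (R)-4-(TBSO)-2,6,6-trimethylcyclohex-1-en-1-yl trifluoromethanesulfonate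
Product: 5 methyl (R)-4-(TBSO)-2,6,6-trimethylcyclohex-1-ene-1-carboxylate
Conditions: Pd(OAc)2 (cat.), PPh3, CO (1 atm), MeOH, Et3N, DMF, 60 °C
Reagents that add atoms: carbon monoxide, [C-]#[O+]; methanol, CO
Why: Palladium-catalysed methoxycarbonylation of the enol triflate (oxidative addition, CO insertion, methanolysis) installs C7 as an ester on the hindered ring carbon C6.

Step 4
Reactants: 5 methyl (R)-4-(TBSO)-2,6,6-trimethylcyclohex-1-ene-1-carboxylate
Product: 6 [(R)-4-(TBSO)-2,6,6-trimethylcyclohex-1-en-1-yl]methanol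
Conditions: iBu2AlH, CH2Cl2, −78 → 0 °C
Reagents that add atoms: none
Why: 1,2-Reduction of the conjugated ester by two hydride transfers should give the allylic alcohol that serves as the handle for directed epoxidation.

Step 5
Reactants: 6 [(R)-4-(TBSO)-2,6,6-trimethylcyclohex-1-en-1-yl]methanol
Product: 7 [(1R,4S,6R)-4-(TBSO)-2,2,6-trimethyl-7-oxabicyclo[4.1.0]heptan-1-yl]methanol (epoxide anti to the silyloxy group)
Conditions: Ti(OiPr)4 (cat.), D-(−)-diethyl tartrate (cat.), tBuOOH, 4 Å molecular sieves, CH2Cl2, −20 °C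
Reagents that add atoms: tert-butyl hydroperoxide, CC(C)(C)OO
Why: Sharpless asymmetric epoxidation: the titanium tartrate bound to the C7 hydroxyl delivers oxygen to the C5=C6 face dictated by D-(−)-tartrate, which is the face anti to the C3 silyloxy group, so C5 (R) and C6 are set together under reagent control.

Step 6
Reactants: 7 [(1R,4S,6R)-4-(TBSO)-2,2,6-trimethyl-7-oxabicyclo[4.1.0]heptan-1-yl]methanol
Product: 8 (1S,4S,6R)-4-(TBSO)-2,2,6-trimethyl-7-oxabicyclo[4.1.0]heptane-1-carbaldehyde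
Conditions: Pr4N[RuO4] (cat.), N-methylmorpholine N-oxide, 4 Å molecular sieves, CH2Cl2, rt
Reagents that add atoms: none
Why: Ley–Griffith oxidation of the primary epoxy alcohol is neutral and should leave the tetrasubstituted epoxide and the silyl ether intact; the aldehyde has no α-hydrogen and cannot epimerise.

Step 7
Reactants: 8 (1S,4S,6R)-4-(TBSO)-2,2,6-trimethyl-7-oxabicyclo[4.1.0]heptane-1-carbaldehyde
Product: 9 (1R,4S,6R)-4-(TBSO)-1-ethynyl-2,2,6-trimethyl-7-oxabicyclo[4.1.0]heptane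
Conditions: dimethyl (1-diazo-2-oxopropyl)phosphonate, K2CO3, MeOH, 0 °C → rt
Reagents that add atoms: dimethyl (1-diazo-2-oxopropyl)phosphonate, COP(=O)(OC)C(=[N+]=[N-])C(C)=O
Why: Ohira–Bestmann (Seyferth–Gilbert) homologation: the diazomethylphosphonate anion formed in methanol adds to the non-enolisable aldehyde and the alkylidene carbene rearranges to the terminal alkyne (C7′≡C8′) without touching the epoxide.

Step 8
Reactants: 10 methyl acetoacetate
Product: 11 methyl (E)-3-(trifluoromethanesulfonyloxy)but-2-enoate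
Conditions: Tf2O, aq. Me4NOH, hexane, 5 °C
Reagents that add atoms: trifluoromethanesulfonic anhydride, FC(F)(F)S(=O)(=O)OS(=O)(=O)C(F)(F)F
Why: O-Triflation of the non-chelated tetramethylammonium enolate of the β-keto ester under biphasic conditions should give the (E)-enol triflate (leaving group trans to the ester), which fixes the later C9′=C10′ geometry.

Step 9
Reactants: 9 (1R,4S,6R)-4-(TBSO)-1-ethynyl-2,2,6-trimethyl-7-oxabicyclo[4.1.0]heptane; 11 methyl (E)-3-(trifluoromethanesulfonyloxy)but-2-enoate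
Product: 12 methyl (E)-5-[(1R,4S,6R)-4-(TBSO)-2,2,6-trimethyl-7-oxabicyclo[4.1.0]heptan-1-yl]-3-methylpent-2-en-4-ynoate
Conditions: Pd(PPh3)4 (cat.), CuI (cat.), iPr2NH, THF, rt
Reagents that add atoms: none
Why: Sonogashira coupling of the terminal alkyne with the electron-poor enol triflate forms C8′–C9′ with retention of the (E) geometry and tolerates the propargylic epoxide.

Step 10
Reactants: 12 methyl (E)-5-[(1R,4S,6R)-4-(TBSO)-2,2,6-trimethyl-7-oxabicyclo[4.1.0]heptan-1-yl]-3-methylpent-2-en-4-ynoate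
Product: 13 (2E)-5-[(2R,4S)-4-(TBSO)-2-hydroxy-2,6,6-trimethylcyclohexylidene]-3-methylpenta-2,4-dien-1-ol with the allene axis (R)
Conditions: iBu2AlH (excess), CH2Cl2, −78 → 0 °C
Reagents that add atoms: none
Why: iBu2AlH reduces the ester and opens the alkynyl epoxide by SN2′ hydride transfer to C8′ from aluminium held on the epoxide oxygen (the known reduction of this epoxy-enyne motif to the allenic carotenoid end group); delivery on the side of the departing oxygen should give the (R) allene axis while the C5′ oxygen keeps its configuration.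

Step 11
Reactants: 13 (2E)-5-[(2R,4S)-4-(TBSO)-2-hydroxy-2,6,6-trimethylcyclohexylidene]-3-methylpenta-2,4-dien-1-ol with the allene axis (R)
Product: 14 (2E)-5-[(2R,4S)-4-(TBSO)-2-hydroxy-2,6,6-trimethylcyclohexylidene]-3-methylpenta-2,4-dienal with the allene axis (R)
Conditions: MnO2, CH2Cl2, rt, dark
Reagents that add atoms: none
Why: MnO2 oxidises only the primary allylic alcohol (allylic oxidation); the tertiary carbinol is inert, and the resulting electron-poor enal stabilises the C8′–O bond that is made next.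

Step 12
Reactants: 14 (2E)-5-[(2R,4S)-4-(TBSO)-2-hydroxy-2,6,6-trimethylcyclohexylidene]-3-methylpenta-2,4-dienal with the allene axis (R)
Product: 15 (2E)-3-[(2S,6S,7aR)-6-(TBSO)-4,4,7a-trimethyl-2,4,5,6,7,7a-hexahydro-1-benzofuran-2-yl]but-2-enal
Conditions: Ph3PAuCl (cat.), AgBF4 (cat.), CH2Cl2, 0 °C → rt, dark
Reagents that add atoms: none
Why: Gold-catalysed 5-endo cycloisomerisation of the α-hydroxyallene closes ring C (O–C8′ bond, C6′=C7′ left in the ring): the C5′ hydroxyl can reach C8′ only in the plane of C5′–C6′, so the (R) axis should be translated into the (8′S) centre, and the electron-withdrawing enal disfavours re-ionisation of the new allylic C–O bond.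

Step 13
Reactants: 16 prop-2-yn-1-ol
Product: 18 (E)-3-iodo-2-methylprop-2-en-1-ol, via alkenylalane 17 (not isolated)
Conditions: Me3Al, Cp2ZrCl2 (cat.), CH2Cl2, 0 °C → rt; then I2, THF, −30 → 0 °C
Reagents that add atoms: trimethylaluminium, C[Al](C)C; iodine, II
Why: Zirconium-catalysed syn-carboalumination (Negishi) adds methyl to the internal and aluminium to the terminal alkyne carbon on the same side, and iodinolysis with retention gives the (E)-iodoalkene that becomes C13′(Me)=C14′–I.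

Step 14
Reactants: 18 (E)-3-iodo-2-methylprop-2-en-1-ol
Product: 19 (E)-3-bromo-1-iodo-2-methylprop-1-ene
Conditions: CBr4, PPh3, CH2Cl2, 0 °C
Reagents that add atoms: tetrabromomethane, BrC(Br)(Br)Br
Why: Appel bromination converts the primary allylic alcohol into the bromide under neutral conditions without touching the vinyl iodide.

Step 15
Reactants: 19 (E)-3-bromo-1-iodo-2-methylprop-1-ene
Product: 20 diethyl [(E)-3-iodo-2-methylprop-2-en-1-yl]phosphonate
Conditions: P(OEt)3 (neat), 90 °C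
Reagents that add atoms: triethyl phosphite, CCOP(OCC)OCC
Why: Michaelis–Arbuzov reaction of the allylic bromide gives the allylic phosphonate; the vinyl iodide is not a substrate for this SN2 process.

Step 16
Reactants: 15 (2E)-3-[(2S,6S,7aR)-6-(TBSO)-4,4,7a-trimethyl-2,4,5,6,7,7a-hexahydro-1-benzofuran-2-yl]but-2-enal; 20 diethyl [(E)-3-iodo-2-methylprop-2-en-1-yl]phosphonate
Product: 22 (2S,6S,7aR)-6-(TBSO)-2-[(2E,4E,6E)-7-iodo-6-methylhepta-2,4,6-trien-2-yl]-4,4,7a-trimethyl-2,4,5,6,7,7a-hexahydro-1-benzofuran, via lithiated phosphonate 21 (not isolated)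
Conditions: 20, LiN(SiMe3)2, THF, −78 °C; then 15, −78 → 0 °C
Reagents that add atoms: none
Why: Horner–Wadsworth–Emmons olefination of the enal with the lithiated allylic phosphonate forms C11′=C12′ with the usual (E) preference and brings in the (E)-C13′=C14′–I unit; addition to the aldehyde at low temperature should outpace γ-deprotonation at C8′.

Step 17
Reactants: 8 (1S,4S,6R)-4-(TBSO)-2,2,6-trimethyl-7-oxabicyclo[4.1.0]heptane-1-carbaldehyde; 23 ethyl (E)-4-(diethoxyphosphoryl)-3-methylbut-2-enoate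
Product: 25 ethyl (2E,4E)-5-[(1S,4S,6R)-4-(TBSO)-2,2,6-trimethyl-7-oxabicyclo[4.1.0]heptan-1-yl]-3-methylpenta-2,4-dienoate, via lithiated phosphonoester 24 (not isolated)
Conditions: 23, LiN(SiMe3)2, THF, −78 °C; then 8, −78 → 0 °C
Reagents that add atoms: none
Why: Horner–Wadsworth–Emmons olefination of the neopentyl epoxy aldehyde with the vinylogous phosphonoacetate builds (E)-C7=C8 and brings in (E)-C9=C10 with the ester as C11; any 9Z isomer should be removable by chromatography.

Step 18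
Reactants: 25 ethyl (2E,4E)-5-[(1S,4S,6R)-4-(TBSO)-2,2,6-trimethyl-7-oxabicyclo[4.1.0]heptan-1-yl]-3-methylpenta-2,4-dienoate
Product: 26 ethyl (2E,4E)-5-[(1R,2R,4S)-4-(TBSO)-1,2-dihydroxy-2,6,6-trimethylcyclohexyl]-3-methylpenta-2,4-dienoate
Conditions: HClO4 (cat.), THF–H2O (1:1), 0 °C
Reagents that add atoms: water, O
Why: Acid-catalysed epoxide hydrolysis: the protonated epoxide opens at the allylic C6–O bond and water enters at C6 anti to the departing oxygen, so C6 is inverted (S to R) while the C5 oxygen keeps its place, giving the 5,6-trans-diol; the conjugated ester disfavours the dihydrofuran rearrangement and the silyl ether keeps the C3 oxygen from attacking C6.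

Step 19
Reactants: 26 ethyl (2E,4E)-5-[(1R,2R,4S)-4-(TBSO)-1,2-dihydroxy-2,6,6-trimethylcyclohexyl]-3-methylpenta-2,4-dienoate
Product: 27 (1R,2R,4S)-4-(TBSO)-1-[(1E,3E)-5-hydroxy-3-methylpenta-1,3-dien-1-yl]-2,6,6-trimethylcyclohexane-1,2-diol
Conditions: iBu2AlH (excess), CH2Cl2, −78 °C
Reagents that add atoms: none
Why: 1,2-Reduction of the dienoate with excess hydride (two equivalents are taken up by the tertiary hydroxyls) should give the allylic alcohol.

Step 20
Reactants: 27 (1R,2R,4S)-4-(TBSO)-1-[(1E,3E)-5-hydroxy-3-methylpenta-1,3-dien-1-yl]-2,6,6-trimethylcyclohexane-1,2-diol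
Product: 28 (2E,4E)-5-[(1R,2R,4S)-4-(TBSO)-1,2-dihydroxy-2,6,6-trimethylcyclohexyl]-3-methylpenta-2,4-dienal
Conditions: MnO2, CH2Cl2, rt, dark
Reagents that add atoms: none
Why: MnO2 oxidises the primary allylic alcohol chemoselectively (allylic oxidation); the tertiary hydroxyls are inert.

Step 21
Reactants: 28 (2E,4E)-5-[(1R,2R,4S)-4-(TBSO)-1,2-dihydroxy-2,6,6-trimethylcyclohexyl]-3-methylpenta-2,4-dienal; 23 ethyl (E)-4-(diethoxyphosphoryl)-3-methylbut-2-enoate
Product: 30 ethyl (2E,4E,6E,8E)-9-[(1R,2R,4S)-4-(TBSO)-1,2-dihydroxy-2,6,6-trimethylcyclohexyl]-3,7-dimethylnona-2,4,6,8-tetraenoate, via sodiated phosphonoester 29 (not isolated)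
Conditions: 23 (excess), NaN(SiMe3)2, THF, −78 °C; then 28, −78 → 0 °C
Reagents that add atoms: none
Why: A second Horner–Wadsworth–Emmons homologation, here with the more reactive sodium salt of the phosphonoester because the vinylogous dienal is a weaker electrophile, forms (E)-C11=C12 and adds (E)-C13=C14 with C15 as the ester; the stabilised phosphonate anion is too weak a base to deprotonate the tertiary alcohols.

Step 22
Reactants: 30 ethyl (2E,4E,6E,8E)-9-[(1R,2R,4S)-4-(TBSO)-1,2-dihydroxy-2,6,6-trimethylcyclohexyl]-3,7-dimethylnona-2,4,6,8-tetraenoate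
Product: 31 (1R,2R,4S)-4-(TBSO)-1-[(1E,3E,5E,7E)-9-hydroxy-3,7-dimethylnona-1,3,5,7-tetraen-1-yl]-2,6,6-trimethylcyclohexane-1,2-diol
Conditions: iBu2AlH (excess), CH2Cl2, −78 °C, dark
Reagents that add atoms: none
Why: 1,2-Reduction of the tetraenoate by hydride gives the allylic alcohol, as for the lower homologue.

Step 23
Reactants: 31 (1R,2R,4S)-4-(TBSO)-1-[(1E,3E,5E,7E)-9-hydroxy-3,7-dimethylnona-1,3,5,7-tetraen-1-yl]-2,6,6-trimethylcyclohexane-1,2-diol
Product: 32 (2E,4E,6E,8E)-9-[(1R,2R,4S)-4-(TBSO)-1,2-dihydroxy-2,6,6-trimethylcyclohexyl]-3,7-dimethylnona-2,4,6,8-tetraenal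
Conditions: MnO2, CH2Cl2, rt, dark
Reagents that add atoms: none
Why: Allylic oxidation with MnO2 gives the C15 aldehyde without touching the tertiary hydroxyls or the polyene.

Step 24
Reactants: 33 dibromomethane
Product: 35 tributyl(dibromomethyl)stannane, via dibromomethyllithium 34 (not isolated)
Conditions: LiN(iPr)2, THF–Et2O, −95 °C; then Bu3SnCl, −95 → −40 °C
Reagents that add atoms: tributyltin chloride, CCCC[Sn](Cl)(CCCC)CCCC
Why: Deprotonation of dibromomethane at very low temperature gives the lithium carbenoid, which is stannylated at carbon before it can decompose (electrophilic trapping of a carbenoid).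

Step 25
Reactants: 32 (2E,4E,6E,8E)-9-[(1R,2R,4S)-4-(TBSO)-1,2-dihydroxy-2,6,6-trimethylcyclohexyl]-3,7-dimethylnona-2,4,6,8-tetraenal; 35 tributyl(dibromomethyl)stannane
Product: 36 (1R,2R,4S)-4-(TBSO)-1-[(1E,3E,5E,7E,9E)-3,7-dimethyl-10-(tributylstannyl)deca-1,3,5,7,9-pentaen-1-yl]-2,6,6-trimethylcyclohexane-1,2-diol
Conditions: CrCl2, LiI, DMF–THF, rt, dark
Reagents that add atoms: none
Why: Takai-type olefination with the geminal dichromium reagent formed from 35 converts the aldehyde into the (E)-alkenylstannane C15=C15′–Sn; the (E) selectivity comes from the anti arrangement of the residues in the β-oxido chromium intermediate, and the reagent tolerates free hydroxyls.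

Step 26
Reactants: 22 (2S,6S,7aR)-6-(TBSO)-2-[(2E,4E,6E)-7-iodo-6-methylhepta-2,4,6-trien-2-yl]-4,4,7a-trimethyl-2,4,5,6,7,7a-hexahydro-1-benzofuran; 36 (1R,2R,4S)-4-(TBSO)-1-[(1E,3E,5E,7E,9E)-3,7-dimethyl-10-(tributylstannyl)deca-1,3,5,7,9-pentaen-1-yl]-2,6,6-trimethylcyclohexane-1,2-diol
Product: 37 3,3′-bis-O-TBS ether of (3S,5R,6R,3′S,5′R,8′S)-5′,8′-epoxy-5,6,5′,8′-tetrahydro-β,β-carotene-3,5,6,3′-tetrol
Conditions: Pd2(dba)3 (cat.), AsPh3, N-methylpyrrolidone, 25 → 40 °C, dark, argon
Reagents that add atoms: none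
Why: Stille coupling: zerovalent palladium inserts into the C14′–I bond of 22 with retention, the C15′–Sn bond of 36 transmetalates with retention (the weakly bound AsPh3 speeds this step), and reductive elimination forms the C15′–C14′ bond and returns the catalyst. The closest known reaction type is the alkenyl–alkenyl Stille coupling of polyenylstannanes with polyenyl iodides used to assemble conjugated polyenes. No ring is closed and no stereocentre is created: the six stereocentres arrive complete in the two halves, and the (E) geometry of C15=C15′ and C13′=C14′ is carried through by the stereoretentive elementary steps. The step needs chemoselectivity for the single C(sp2)–I and C(sp2)–Sn bonds and preservation of all eight chain double bonds; this is secured because both reacting carbons are unhindered terminal CH groups and because alkenylpalladium intermediates have no pathway for β-hydride loss. The medium is neutral, so the allylic C8′–O bond of ring C and the tertiary allylic C6–OH should survive. Free tertiary hydroxyls do not interfere with palladium or tin, so no further protection is needed.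

Step 27
Reactants: 37 3,3′-bis-O-TBS ether of (3S,5R,6R,3′S,5′R,8′S)-5′,8′-epoxy-5,6,5′,8′-tetrahydro-β,β-carotene-3,5,6,3′-tetrol
Product: 38 (3S,5R,6R,3′S,5′R,8′S)-5′,8′-epoxy-5,6,5′,8′-tetrahydro-β,β-carotene-3,5,6,3′-tetrol
Conditions: Bu4NF, THF, 0 °C → rt, dark
Reagents that add atoms: none
Why: Fluoride-induced cleavage of the two secondary silyl ethers (Si–F bond formation) under basic, non-acidic conditions frees C3–OH and C3′–OH without endangering ring C or the polyene.

## Compound list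

1 | (4R,6R)-4-hydroxy-2,2,6-trimethylcyclohexanone [(−)-actinol] | O=C1C(C)(C)C[C@H](O)C[C@H]1C | starting material
2 | (4R,6R)-4-(TBSO)-2,2,6-trimethylcyclohexanone | O=C1C(C)(C)C[C@H](O[Si](C)(C)C(C)(C)C)C[C@H]1C | intermediate
3 | lithium enolate of 2 | CC1=C(O[Li])C(C)(C)C[C@H](O[Si](C)(C)C(C)(C)C)C1 | intermediate
4 | (R)-4-(TBSO)-2,6,6-trimethylcyclohex-1-en-1-yl trifluoromethanesulfonate | CC1=C(OS(=O)(=O)C(F)(F)F)C(C)(C)C[C@H](O[Si](C)(C)C(C)(C)C)C1 | intermediate
5 | methyl (R)-4-(TBSO)-2,6,6-trimethylcyclohex-1-ene-1-carboxylate | CC1=C(C(=O)OC)C(C)(C)C[C@H](O[Si](C)(C)C(C)(C)C)C1 | intermediate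
6 | [(R)-4-(TBSO)-2,6,6-trimethylcyclohex-1-en-1-yl]methanol | CC1=C(CO)C(C)(C)C[C@H](O[Si](C)(C)C(C)(C)C)C1 | intermediate
7 | [(1R,4S,6R)-4-(TBSO)-2,2,6-trimethyl-7-oxabicyclo[4.1.0]heptan-1-yl]methanol | OC[C@]1(O2)C(C)(C)C[C@H](O[Si](C)(C)C(C)(C)C)C[C@]12C | intermediate
8 | (1S,4S,6R)-4-(TBSO)-2,2,6-trimethyl-7-oxabicyclo[4.1.0]heptane-1-carbaldehyde | O=C[C@]1(O2)C(C)(C)C[C@H](O[Si](C)(C)C(C)(C)C)C[C@]12C | intermediate
9 | (1R,4S,6R)-4-(TBSO)-1-ethynyl-2,2,6-trimethyl-7-oxabicyclo[4.1.0]heptane | C#C[C@]1(O2)C(C)(C)C[C@H](O[Si](C)(C)C(C)(C)C)C[C@]12C | intermediate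
10 | methyl acetoacetate | COC(=O)CC(C)=O | starting material
11 | methyl (E)-3-(trifluoromethanesulfonyloxy)but-2-enoate | COC(=O)/C=C(\C)OS(=O)(=O)C(F)(F)F | intermediate
12 | methyl (E)-5-[(1R,4S,6R)-4-(TBSO)-2,2,6-trimethyl-7-oxabicyclo[4.1.0]heptan-1-yl]-3-methylpent-2-en-4-ynoate | COC(=O)/C=C(\C)C#C[C@]1(O2)C(C)(C)C[C@H](O[Si](C)(C)C(C)(C)C)C[C@]12C | intermediate
13 | (2E)-5-[(2R,4S)-4-(TBSO)-2-hydroxy-2,6,6-trimethylcyclohexylidene]-3-methylpenta-2,4-dien-1-ol, allene axis (R) | OC/C=C(\C)C([H])=[C@@]=C1C(C)(C)C[C@H](O[Si](C)(C)C(C)(C)C)C[C@@]1(C)O | intermediate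
14 | (2E)-5-[(2R,4S)-4-(TBSO)-2-hydroxy-2,6,6-trimethylcyclohexylidene]-3-methylpenta-2,4-dienal, allene axis (R) | O=C/C=C(\C)C([H])=[C@@]=C1C(C)(C)C[C@H](O[Si](C)(C)C(C)(C)C)C[C@@]1(C)O | intermediate
15 | (2E)-3-[(2S,6S,7aR)-6-(TBSO)-4,4,7a-trimethyl-2,4,5,6,7,7a-hexahydro-1-benzofuran-2-yl]but-2-enal | O=C/C=C(\C)[C@@H]1C=C2C(C)(C)C[C@H](O[Si](C)(C)C(C)(C)C)C[C@@]2(C)O1 | intermediate
16 | prop-2-yn-1-ol | C#CCO | starting material
17 | (E)-alkenylalane: dimethyl[(E)-3-(dimethylalumanyloxy)-2-methylprop-1-en-1-yl]alumane | C[Al](C)OC/C(C)=C/[Al](C)C | intermediate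
18 | (E)-3-iodo-2-methylprop-2-en-1-ol | OC/C(C)=C/I | intermediate
19 | (E)-3-bromo-1-iodo-2-methylprop-1-ene | BrC/C(C)=C/I | intermediate
20 | diethyl [(E)-3-iodo-2-methylprop-2-en-1-yl]phosphonate | CCOP(=O)(OCC)C/C(C)=C/I | intermediate
21 | lithiated phosphonate (C1 carbanion of 20) | [Li]C(/C(C)=C/I)P(=O)(OCC)OCC | intermediate
22 | (2S,6S,7aR)-6-(TBSO)-2-[(2E,4E,6E)-7-iodo-6-methylhepta-2,4,6-trien-2-yl]-4,4,7a-trimethyl-2,4,5,6,7,7a-hexahydro-1-benzofuran | I/C=C(C)/C=C/C=C(\C)[C@@H]1C=C2C(C)(C)C[C@H](O[Si](C)(C)C(C)(C)C)C[C@@]2(C)O1 | intermediate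
23 | ethyl (E)-4-(diethoxyphosphoryl)-3-methylbut-2-enoate (triethyl 3-methyl-4-phosphonocrotonate) | CCOC(=O)/C=C(\C)CP(=O)(OCC)OCC | starting material
24 | lithiated phosphonoester (lithium salt of the C4 carbanion of 23) | [Li]C(/C(C)=C/C(=O)OCC)P(=O)(OCC)OCC | intermediate
25 | ethyl (2E,4E)-5-[(1S,4S,6R)-4-(TBSO)-2,2,6-trimethyl-7-oxabicyclo[4.1.0]heptan-1-yl]-3-methylpenta-2,4-dienoate | CCOC(=O)/C=C(C)/C=C/[C@]1(O2)C(C)(C)C[C@H](O[Si](C)(C)C(C)(C)C)C[C@]12C | intermediate
26 | ethyl (2E,4E)-5-[(1R,2R,4S)-4-(TBSO)-1,2-dihydroxy-2,6,6-trimethylcyclohexyl]-3-methylpenta-2,4-dienoate | CCOC(=O)/C=C(C)/C=C/[C@@]1(O)C(C)(C)C[C@H](O[Si](C)(C)C(C)(C)C)C[C@@]1(C)O | intermediate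
27 | (1R,2R,4S)-4-(TBSO)-1-[(1E,3E)-5-hydroxy-3-methylpenta-1,3-dien-1-yl]-2,6,6-trimethylcyclohexane-1,2-diol | OC/C=C(C)/C=C/[C@@]1(O)C(C)(C)C[C@H](O[Si](C)(C)C(C)(C)C)C[C@@]1(C)O | intermediate
28 | (2E,4E)-5-[(1R,2R,4S)-4-(TBSO)-1,2-dihydroxy-2,6,6-trimethylcyclohexyl]-3-methylpenta-2,4-dienal | O=C/C=C(C)/C=C/[C@@]1(O)C(C)(C)C[C@H](O[Si](C)(C)C(C)(C)C)C[C@@]1(C)O | intermediate
29 | sodiated phosphonoester (sodium salt of the C4 carbanion of 23) | [Na]C(/C(C)=C/C(=O)OCC)P(=O)(OCC)OCC | intermediate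
30 | ethyl (2E,4E,6E,8E)-9-[(1R,2R,4S)-4-(TBSO)-1,2-dihydroxy-2,6,6-trimethylcyclohexyl]-3,7-dimethylnona-2,4,6,8-tetraenoate | CCOC(=O)/C=C(C)/C=C/C=C(C)/C=C/[C@@]1(O)C(C)(C)C[C@H](O[Si](C)(C)C(C)(C)C)C[C@@]1(C)O | intermediate
31 | (1R,2R,4S)-4-(TBSO)-1-[(1E,3E,5E,7E)-9-hydroxy-3,7-dimethylnona-1,3,5,7-tetraen-1-yl]-2,6,6-trimethylcyclohexane-1,2-diol | OC/C=C(C)/C=C/C=C(C)/C=C/[C@@]1(O)C(C)(C)C[C@H](O[Si](C)(C)C(C)(C)C)C[C@@]1(C)O | intermediate
32 | (2E,4E,6E,8E)-9-[(1R,2R,4S)-4-(TBSO)-1,2-dihydroxy-2,6,6-trimethylcyclohexyl]-3,7-dimethylnona-2,4,6,8-tetraenal | O=C/C=C(C)/C=C/C=C(C)/C=C/[C@@]1(O)C(C)(C)C[C@H](O[Si](C)(C)C(C)(C)C)C[C@@]1(C)O | intermediate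
33 | dibromomethane | BrCBr | starting material
34 | dibromomethyllithium | [Li]C(Br)Br | intermediate
35 | tributyl(dibromomethyl)stannane | CCCC[Sn](CCCC)(CCCC)C(Br)Br | intermediate
36 | (1R,2R,4S)-4-(TBSO)-1-[(1E,3E,5E,7E,9E)-3,7-dimethyl-10-(tributylstannyl)deca-1,3,5,7,9-pentaen-1-yl]-2,6,6-trimethylcyclohexane-1,2-diol | CCCC[Sn](CCCC)(CCCC)/C=C/C=C(C)/C=C/C=C(C)/C=C/[C@@]1(O)C(C)(C)C[C@H](O[Si](C)(C)C(C)(C)C)C[C@@]1(C)O | intermediate
37 | 3,3′-bis-O-TBS ether of 38 | CC(/C=C/C=C(C)/C=C/[C@@]1(O)C(C)(C)C[C@H](O[Si](C)(C)C(C)(C)C)C[C@@]1(C)O)=C\C=C\C=C(C)\C=C\C=C(/C)[C@@H]1C=C2C(C)(C)C[C@H](O[Si](C)(C)C(C)(C)C)C[C@@]2(C)O1 | intermediate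
38 | (3S,5R,6R,3′S,5′R,8′S)-5′,8′-epoxy-5,6,5′,8′-tetrahydro-β,β-carotene-3,5,6,3′-tetrol | CC(/C=C/C=C(C)/C=C/[C@@]1(O)C(C)(C)C[C@H](O)C[C@@]1(C)O)=C\C=C\C=C(C)\C=C\C=C(/C)[C@@H]1C=C2C(C)(C)C[C@H](O)C[C@@]2(C)O1 | target

## Step count and risks

Total step count: 27. Longest linear sequence: 16 steps (steps 1–6, 17–23, 25, 26, 27).

**Step 18 (epoxide hydrolysis).** The opening may lose its course: water may enter at C5 instead of C6, C6 may ionise fully and be captured with retention, the C5 oxygen may close onto C8 to a dihydrofuran, or the silyl ether may be hydrolysed first so that the C3 hydroxyl captures C6. The fallback sets out from 6 and returns at 26. Sharpless epoxidation of 6 with L-(+)-diethyl tartrate should give the syn epoxy alcohol F1. Dilute aqueous acid should then open the epoxide at C5 (tertiary, and remote from the inductively deactivated, doubly flanked C6) with inversion, which leads to the same 5,6-trans arrangement in the triol F2. Selective oxidation of the primary alcohol (TEMPO, PhI(OAc)2) should give the α-hydroxy aldehyde F3, and Horner–Wadsworth–Emmons reaction with 24 then gives 26.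

**Step 12 (ring C closure, together with the axial sense set in step 10).** The axis-to-centre transfer may erode through gold-induced ionisation of the new allylic C8′–O bond, the vinylallene may take a Nazarov-type path to a cyclopentadiene, or the hydride in step 10 may have been delivered to the other face so that the wrong axis is carried forward. The fallback sets out from 25 and returns at 15; it uses the acid-catalysed epoxide-to-furanoid rearrangement. Brief treatment of 25 with a trace of HCl in CHCl3 should give the dihydrofuran ester F4 together with its C8′ epimer F5. The two are separated by chromatography and F5 is re-equilibrated under the same acid. Reduction of F4 with iBu2AlH gives the allylic alcohol F6, and MnO2 oxidation gives 15.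

**Step 26 (fragment union).** The pentaenylstannane may be lost by protodestannylation or homocoupling, transmetalation may be slow, and the polyene may isomerise under palladium and light. The fallback sets out from 32 and returns at 37; it replaces tin by boron. Takai-type borylolefination of 32 (Cl2CHB(pin), CrCl2, LiI, THF) should give the pentaenyl pinacol boronate F7. Suzuki–Miyaura coupling of F7 with 22 (Pd(PPh3)4, TlOEt, THF–H2O, rt, dark) then forms the same C15′–C14′ bond and gives 37.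

## Further compounds

F1 | step 18 | [(1S,4S,6S)-4-(TBSO)-2,2,6-trimethyl-7-oxabicyclo[4.1.0]heptan-1-yl]methanol (epoxide syn to the silyloxy group) | OC[C@@]1(O2)C(C)(C)C[C@H](O[Si](C)(C)C(C)(C)C)C[C@@]12C
F2 | step 18 | (1S,2R,4S)-4-(TBSO)-1-(hydroxymethyl)-2,6,6-trimethylcyclohexane-1,2-diol | OC[C@@]1(O)C(C)(C)C[C@H](O[Si](C)(C)C(C)(C)C)C[C@@]1(C)O
F3 | step 18 | (1R,2R,4S)-4-(TBSO)-1,2-dihydroxy-2,6,6-trimethylcyclohexane-1-carbaldehyde | O=C[C@@]1(O)C(C)(C)C[C@H](O[Si](C)(C)C(C)(C)C)C[C@@]1(C)O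
F4 | step 12 | ethyl (2E)-3-[(2S,6S,7aR)-6-(TBSO)-4,4,7a-trimethyl-2,4,5,6,7,7a-hexahydro-1-benzofuran-2-yl]but-2-enoate | CCOC(=O)/C=C(\C)[C@@H]1C=C2C(C)(C)C[C@H](O[Si](C)(C)C(C)(C)C)C[C@@]2(C)O1
F5 | step 12 | ethyl (2E)-3-[(2R,6S,7aR)-6-(TBSO)-4,4,7a-trimethyl-2,4,5,6,7,7a-hexahydro-1-benzofuran-2-yl]but-2-enoate | CCOC(=O)/C=C(\C)[C@H]1C=C2C(C)(C)C[C@H](O[Si](C)(C)C(C)(C)C)C[C@@]2(C)O1
F6 | step 12 | (2E)-3-[(2S,6S,7aR)-6-(TBSO)-4,4,7a-trimethyl-2,4,5,6,7,7a-hexahydro-1-benzofuran-2-yl]but-2-en-1-ol | OC/C=C(\C)[C@@H]1C=C2C(C)(C)C[C@H](O[Si](C)(C)C(C)(C)C)C[C@@]2(C)O1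
F7 | step 26 | (1R,2R,4S)-4-(TBSO)-1-[(1E,3E,5E,7E,9E)-3,7-dimethyl-10-(4,4,5,5-tetramethyl-1,3,2-dioxaborolan-2-yl)deca-1,3,5,7,9-pentaen-1-yl]-2,6,6-trimethylcyclohexane-1,2-diol | CC1(C)OB(/C=C/C=C(C)/C=C/C=C(C)/C=C/[C@@]2(O)C(C)(C)C[C@H](O[Si](C)(C)C(C)(C)C)C[C@@]2(C)O)OC1(C)C
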